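**Retrosynthetic overview**

1. Target 25 comes from 22 by O-methylation of the C7 phenol, fluoride desilylation and hydrogenolysis of the aryl benzyl ether.
2. The strategy rests on ring A carrying oxygen on two adjacent carbons: C7a (the ring oxygen O1) and C7 (OMe), with C7a–C3a fused to the dihydrofuran. Cutting C7a–C3a and C7–C6 turns ring A into a 2,4-disubstituted furan plus an ethynyl ether on the C2 oxygen (21), and the furan oxygen becomes the C7 oxygen.
3. Ynol ether 21 comes from alcohol 17 and trichloroethylene 18. Alcohol 17 comes from an Evans syn-aldol of furylacetyl imide 10 with aldehyde 12, which sets C2 and C3, followed by reduction and primary silylation.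
4. Imide 10 comes from 4-bromofuran-2-carbaldehyde 2 by B-alkyl Suzuki coupling with 1, one-carbon homologation and acylation of auxiliary 8. Aldehyde 12 comes from syringaldehyde 11.
5. Ring order: the furan and the syringyl ring are bought; ring A and the dihydrofuran ring are closed together in step 10.

Key step: step 10

Remark: the C3 hydroxymethyl oxygen is carried as a triisopropylsilyl ether, because a 1,3-related alkoxide is generated in step 9 and the bulkier group resists O-to-O silyl migration. Simple salts (alkoxides, phenoxides, carboxylates) of numbered compounds are not numbered separately.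

**Route**

Step 1
Reactants: 1 allyloxy-tert-butyldimethylsilane; 2 4-bromofuran-2-carbaldehyde
Product: 4 4-[3-(tert-butyldimethylsilyloxy)propyl]furan-2-carbaldehyde, via B-alkyl-9-BBN 3 (not isolated)
Conditions: 1 (1.4 equiv), 9-BBN (1.3 equiv), THF, 0 °C to rt; then 3 M aq K3PO4, 2, PdCl2(dppf) (5 mol%), DMF, 50 °C
Reagents that add atoms: none
Why: Anti-Markovnikov hydroboration followed by B-alkyl Suzuki–Miyaura coupling should work because the 2-formyl group activates the C4–Br bond toward oxidative addition to zerovalent palladium, and the aqueous base converts the borane to its borate before it can reduce the aldehyde.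

Step 2
Reactants: 4 4-[3-(tert-butyldimethylsilyloxy)propyl]furan-2-carbaldehyde
Product: 6 2-{4-[3-(tert-butyldimethylsilyloxy)propyl]furan-2-yl}acetonitrile, via N-(1-tosylvinyl)formamide potassium salt 5 (not isolated)
Conditions: TosMIC (1.2 equiv), t-BuOK (2.4 equiv), DME, −50 °C; then MeOH, 65 °C
Reagents that add atoms: p-toluenesulfonylmethyl isocyanide (TosMIC), Cc1ccc(cc1)S(=O)(=O)C[N+]#[C-]
Why: In the Van Leusen reductive cyanation the TosMIC anion adds to the aldehyde, the adduct cyclises and ring-opens at low temperature to the formamide salt, and methanolysis then removes the formyl group and sulfinate to leave the nitrile with one more carbon.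

Step 3
Reactants: 6 2-{4-[3-(tert-butyldimethylsilyloxy)propyl]furan-2-yl}acetonitrile
Product: 7 2-{4-[3-(tert-butyldimethylsilyloxy)propyl]furan-2-yl}acetic acid
Conditions: KOH, EtOH–H2O, 80 °C; then cold aq KHSO4 to pH 4
Reagents that add atoms: potassium hydroxide, [K+].[OH-]; water, O
Why: Alkaline nitrile hydrolysis should be tolerated by the furan and by the primary tert-butyldimethylsilyl ether, whose hindered silicon resists hydroxide, and the buffered acidification avoids acid damage to both.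

Step 4
Reactants: 7 2-{4-[3-(tert-butyldimethylsilyloxy)propyl]furan-2-yl}acetic acid; 8 (S)-4-benzyloxazolidin-2-one
Product: 10 (S)-4-benzyl-3-(2-{4-[3-(tert-butyldimethylsilyloxy)propyl]furan-2-yl}acetyl)oxazolidin-2-one, via mixed pivalic anhydride 9 (not isolated)
Conditions: PivCl, Et3N, THF, −20 °C; then LiCl, 8, −20 °C to rt
Reagents that add atoms: none
Why: N-acylation of the oxazolidinone through the mixed pivalic anhydride under LiCl/Et3N activation avoids strong base at the acidic furylacetyl CH2.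

Step 5
Reactants: 11 syringaldehyde
Product: 12 4-benzyloxy-3,5-dimethoxybenzaldehyde
Conditions: BnBr, K2CO3, DMF, 60 °C
Reagents that add atoms: benzyl bromide, BrCc1ccccc1
Why: Williamson etherification of the only phenol gives a protecting group that survives the organometallic steps and is removed last by hydrogenolysis.

Step 6
Reactants: 10 (S)-4-benzyl-3-(2-{4-[3-(tert-butyldimethylsilyloxy)propyl]furan-2-yl}acetyl)oxazolidin-2-one; 12 4-benzyloxy-3,5-dimethoxybenzaldehyde
Product: 15 (S)-4-benzyl-3-[(2R,3S)-3-(4-benzyloxy-3,5-dimethoxyphenyl)-2-{4-[3-(tert-butyldimethylsilyloxy)propyl]furan-2-yl}-3-hydroxypropanoyl]oxazolidin-2-one, via Z-boron enolate 13 (not isolated), via boron aldolate 14 (not isolated)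
Conditions: Bu2BOTf, iPr2NEt, CH2Cl2, −78 to 0 °C; 12, −78 to 0 °C; then pH 7 buffer, MeOH, 30% H2O2, 0 °C
Reagents that add atoms: none
Why: In the Evans syn-aldol the Z-boron enolate reacts through a chair Zimmerman–Traxler transition state on the face away from the auxiliary benzyl group, which sets the α-carbon (R, future C3) and the carbinol carbon (S, future C2) in the syn relationship that becomes 2,3-trans in the ring.

Step 7
Reactants: 15 the syn-aldol imide
Product: 16 (1S,2R)-1-(4-benzyloxy-3,5-dimethoxyphenyl)-2-{4-[3-(tert-butyldimethylsilyloxy)propyl]furan-2-yl}propane-1,3-diol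
Conditions: LiBH4, MeOH (2 equiv), THF, 0 °C
Reagents that add atoms: none
Why: LiBH4 cleaves the imide reductively to the primary alcohol and frees the auxiliary, and the low temperature limits retro-aldol cleavage and α-epimerisation.

Step 8
Reactants: 16 the 1,3-diol
Product: 17 (1S,2R)-1-(4-benzyloxy-3,5-dimethoxyphenyl)-2-{4-[3-(tert-butyldimethylsilyloxy)propyl]furan-2-yl}-3-(triisopropylsilyloxy)propan-1-ol
Conditions: TIPSCl, imidazole, DMF, 0 °C to rt
Reagents that add atoms: chlorotriisopropylsilane, CC(C)[Si](Cl)(C(C)C)C(C)C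
Why: The bulky silyl chloride reacts selectively at the primary hydroxyl and leaves the hindered benzylic secondary alcohol free.

Step 9
Reactants: 17 the secondary alcohol; 18 trichloroethylene
Product: 21 (1S,2R)-1-(4-benzyloxy-3,5-dimethoxyphenyl)-2-{4-[3-(tert-butyldimethylsilyloxy)propyl]furan-2-yl}-3-(triisopropylsilyloxy)propyl ethynyl ether, via E-dichlorovinyl ether 19 (not isolated), via lithium alkynyl ether 20 (not isolated)
Conditions: KH (1.5 equiv), THF, 0 °C; 18, 0 °C to rt; then n-BuLi (2.5 equiv), −78 to −40 °C; MeOH, −78 °C; H2O; filtration through Et3N-deactivated silica at 0 °C, used at once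
Reagents that add atoms: none
Why: The alkoxide adds to dichloroacetylene formed in situ from trichloroethylene to give the dichlorovinyl ether, and n-BuLi then effects dehydrochlorination and chlorine–lithium exchange to the lithium alkynyl ether, which is protonated cold; this is the established synthesis of terminal ynol ethers from secondary alcohols.

Step 10
Reactants: 21 the ethynyl ether
Product: 22 (2S,3R)-2-(4-benzyloxy-3,5-dimethoxyphenyl)-5-[3-(tert-butyldimethylsilyloxy)propyl]-3-[(triisopropylsilyloxy)methyl]-2,3-dihydrobenzofuran-7-ol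
Conditions: Ph3PAuNTf2 (3 mol%), 4 Å MS, CH2Cl2, 0 °C to rt
Reagents that add atoms: none
Why: The cationic monovalent gold centre binds the ynol ether, whose oxygen makes the O-bearing alkyne carbon electrophilic, and the furan C2=C3 bond adds to it at furan C2 to give a cyclopropyl gold carbenoid that opens with furan C2–O cleavage to a dienal carbenoid; the aldehyde oxygen then closes on the carbenoid carbon to an oxepine whose arene oxide valence isomer opens to the phenol. This is the gold-catalysed furan-yne phenol synthesis in its known ynol ether variant, which converts 2-(furan-2-yl)ethyl ethynyl ethers into 7-hydroxy-2,3-dihydrobenzofurans. The dihydrofuran ring closes 5-exo-dig when the C7a–C3a bond forms, and ring A closes by the 6π electrocyclisation of the oxepine that makes the C7–C6 bond. No stereocentre is formed: C2 and C3 sit on the tether, no bond to them is touched, and the trans (2S,3R) arrangement of 21 is carried over. The step needs the 7-OH regiochemistry, secured because opening the arene oxide at C6–O gives a cation that O1 on C7a stabilises, and it needs the furan to outrun the trialkoxyphenyl ring, water and benzylic C–O ionisation, for which the more nucleophilic furan, the five-membered closure, molecular sieves and 0 °C are relied on.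

Step 11
Reactants: 22 the 7-hydroxydihydrobenzofuran
Product: 23 (2S,3R)-2-(4-benzyloxy-3,5-dimethoxyphenyl)-5-[3-(tert-butyldimethylsilyloxy)propyl]-7-methoxy-3-[(triisopropylsilyloxy)methyl]-2,3-dihydrobenzofuran
Conditions: MeI, K2CO3, acetone, 40 °C
Reagents that add atoms: iodomethane, CI
Why: Williamson O-methylation of the only free phenol; the other oxygens are blocked as benzyl and silyl ethers.

Step 12
Reactants: 23 the fully protected dihydrobenzofuran
Product: 24 3-[(2S,3R)-2-(4-benzyloxy-3,5-dimethoxyphenyl)-3-(hydroxymethyl)-7-methoxy-2,3-dihydrobenzofuran-5-yl]propan-1-ol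
Conditions: TBAF (3 equiv), THF, 0 °C to rt
Reagents that add atoms: none
Why: Fluoride cleaves both primary silyl ethers, and with the syringyl oxygen still benzylated no quinone methide can open the ring under the basic conditions.

Step 13
Reactants: 24 the benzyl-protected diol
Product: 25 4-[(2S,3R)-3-(hydroxymethyl)-5-(3-hydroxypropyl)-7-methoxy-2,3-dihydrobenzofuran-2-yl]-2,6-dimethoxyphenol (target)
Conditions: H2 (1 atm), 10% Pd/C, EtOAc–MeOH, rt, stopped at full conversion
Reagents that add atoms: none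
Why: Hydrogenolysis of an aryl benzyl ether at ambient pressure in neutral solvent should be much faster than cleavage of the cyclic benzylic C2–O1 bond, so the stereocentres are left intact.

**Compound list**

1 | allyloxy-tert-butyldimethylsilane | C=CCO[Si](C)(C)C(C)(C)C | starting material
2 | 4-bromofuran-2-carbaldehyde | O=Cc1cc(Br)co1 | starting material
3 | B-[3-(tert-butyldimethylsilyloxy)propyl]-9-borabicyclo[3.3.1]nonane, formed in situ | CC(C)(C)[Si](C)(C)OCCCB1C2CCCC1CCC2 | intermediate
4 | 4-[3-(tert-butyldimethylsilyloxy)propyl]furan-2-carbaldehyde | O=Cc1cc(CCCO[Si](C)(C)C(C)(C)C)co1 | intermediate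
5 | potassium salt of N-(2-{4-[3-(tert-butyldimethylsilyloxy)propyl]furan-2-yl}-1-tosylvinyl)formamide, alkene geometry not assigned, formed in situ | [K+].O=C[N-]C(=Cc1cc(CCCO[Si](C)(C)C(C)(C)C)co1)S(=O)(=O)c1ccc(C)cc1 | intermediate
6 | 2-{4-[3-(tert-butyldimethylsilyloxy)propyl]furan-2-yl}acetonitrile | N#CCc1cc(CCCO[Si](C)(C)C(C)(C)C)co1 | intermediate
7 | 2-{4-[3-(tert-butyldimethylsilyloxy)propyl]furan-2-yl}acetic acid | OC(=O)Cc1cc(CCCO[Si](C)(C)C(C)(C)C)co1 | intermediate
8 | (S)-4-benzyloxazolidin-2-one | O=C1N[C@@H](Cc2ccccc2)CO1 | starting material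
9 | mixed anhydride of 7 and pivalic acid, formed in situ | CC(C)(C)C(=O)OC(=O)Cc1cc(CCCO[Si](C)(C)C(C)(C)C)co1 | intermediate
10 | (S)-4-benzyl-3-(2-{4-[3-(tert-butyldimethylsilyloxy)propyl]furan-2-yl}acetyl)oxazolidin-2-one | O=C1OC[C@H](Cc2ccccc2)N1C(=O)Cc1cc(CCCO[Si](C)(C)C(C)(C)C)co1 | intermediate
11 | syringaldehyde | COc1cc(C=O)cc(OC)c1O | starting material
12 | 4-benzyloxy-3,5-dimethoxybenzaldehyde | COc1cc(C=O)cc(OC)c1OCc1ccccc1 | intermediate
13 | Z-dibutylboron enolate of 10, formed in situ | CCCCB(CCCC)O/C(=C\c1cc(CCCO[Si](C)(C)C(C)(C)C)co1)N1[C@@H](Cc2ccccc2)COC1=O | intermediate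
14 | O-dibutylboryl aldolate of 15, formed in situ | O=C1OC[C@H](Cc2ccccc2)N1C(=O)[C@@H](c1cc(CCCO[Si](C)(C)C(C)(C)C)co1)[C@H](OB(CCCC)CCCC)c1cc(OC)c(OCc2ccccc2)c(OC)c1 | intermediate
15 | (S)-4-benzyl-3-[(2R,3S)-3-(4-benzyloxy-3,5-dimethoxyphenyl)-2-{4-[3-(tert-butyldimethylsilyloxy)propyl]furan-2-yl}-3-hydroxypropanoyl]oxazolidin-2-one | O=C1OC[C@H](Cc2ccccc2)N1C(=O)[C@@H](c1cc(CCCO[Si](C)(C)C(C)(C)C)co1)[C@H](O)c1cc(OC)c(OCc2ccccc2)c(OC)c1 | intermediate
16 | (1S,2R)-1-(4-benzyloxy-3,5-dimethoxyphenyl)-2-{4-[3-(tert-butyldimethylsilyloxy)propyl]furan-2-yl}propane-1,3-diol | OC[C@@H](c1cc(CCCO[Si](C)(C)C(C)(C)C)co1)[C@H](O)c1cc(OC)c(OCc2ccccc2)c(OC)c1 | intermediate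
17 | (1S,2R)-1-(4-benzyloxy-3,5-dimethoxyphenyl)-2-{4-[3-(tert-butyldimethylsilyloxy)propyl]furan-2-yl}-3-(triisopropylsilyloxy)propan-1-ol | CC(C)[Si](C(C)C)(C(C)C)OC[C@@H](c1cc(CCCO[Si](C)(C)C(C)(C)C)co1)[C@H](O)c1cc(OC)c(OCc2ccccc2)c(OC)c1 | intermediate
18 | trichloroethylene | ClC=C(Cl)Cl | starting material
19 | (E)-1,2-dichlorovinyl ether of 17, (1S,2R), formed in situ | CC(C)[Si](C(C)C)(C(C)C)OC[C@@H](c1cc(CCCO[Si](C)(C)C(C)(C)C)co1)[C@H](O/C(Cl)=C\Cl)c1cc(OC)c(OCc2ccccc2)c(OC)c1 | intermediate
20 | lithium acetylide of 21, (1S,2R), formed in situ | CC(C)[Si](C(C)C)(C(C)C)OC[C@@H](c1cc(CCCO[Si](C)(C)C(C)(C)C)co1)[C@H](OC#C[Li])c1cc(OC)c(OCc2ccccc2)c(OC)c1 | intermediate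
21 | (1S,2R)-1-(4-benzyloxy-3,5-dimethoxyphenyl)-2-{4-[3-(tert-butyldimethylsilyloxy)propyl]furan-2-yl}-3-(triisopropylsilyloxy)propyl ethynyl ether | CC(C)[Si](C(C)C)(C(C)C)OC[C@@H](c1cc(CCCO[Si](C)(C)C(C)(C)C)co1)[C@H](OC#C)c1cc(OC)c(OCc2ccccc2)c(OC)c1 | intermediate
22 | (2S,3R)-2-(4-benzyloxy-3,5-dimethoxyphenyl)-5-[3-(tert-butyldimethylsilyloxy)propyl]-3-[(triisopropylsilyloxy)methyl]-2,3-dihydrobenzofuran-7-ol | COc1cc([C@H]2Oc3c(O)cc(CCCO[Si](C)(C)C(C)(C)C)cc3[C@@H]2CO[Si](C(C)C)(C(C)C)C(C)C)cc(OC)c1OCc1ccccc1 | intermediate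
23 | (2S,3R)-2-(4-benzyloxy-3,5-dimethoxyphenyl)-5-[3-(tert-butyldimethylsilyloxy)propyl]-7-methoxy-3-[(triisopropylsilyloxy)methyl]-2,3-dihydrobenzofuran | COc1cc([C@H]2Oc3c(OC)cc(CCCO[Si](C)(C)C(C)(C)C)cc3[C@@H]2CO[Si](C(C)C)(C(C)C)C(C)C)cc(OC)c1OCc1ccccc1 | intermediate
24 | 3-[(2S,3R)-2-(4-benzyloxy-3,5-dimethoxyphenyl)-3-(hydroxymethyl)-7-methoxy-2,3-dihydrobenzofuran-5-yl]propan-1-ol | COc1cc([C@H]2Oc3c(OC)cc(CCCO)cc3[C@@H]2CO)cc(OC)c1OCc1ccccc1 | intermediate
25 | 4-[(2S,3R)-3-(hydroxymethyl)-5-(3-hydroxypropyl)-7-methoxy-2,3-dihydrobenzofuran-2-yl]-2,6-dimethoxyphenol | COc1cc([C@H]2Oc3c(OC)cc(CCCO)cc3[C@@H]2CO)cc(OC)c1O | target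

**Step count and risks**

Total steps: 13. Longest linear sequence: 12 (steps 1–4 and 6–13); step 5 is a one-step side branch.

Steps most likely to fail:

1. Step 10 (key step). The electron-rich benzylic ynol ether may ionise at its C–O bond or rearrange sigmatropically, or the activated alkyne may be captured by water or by the trialkoxyphenyl ring, before the furan attacks. The fallback takes ring A from a preformed guaiacol and closes the dihydrofuran by acid; it sets out from aldehyde 12 and auxiliary 8 and comes back at target 25. Commercial 4-(3-hydroxypropyl)-2-methoxyphenol (COc1cc(CCCO)ccc1O) would be O-allylated at the phenol (allyl bromide, K2CO3, acetone) to 3-[4-(allyloxy)-3-methoxyphenyl]propan-1-ol F1 and silylated (TBSCl, imidazole) to its tert-butyldimethylsilyl ether F2. Heating (N,N-diethylaniline, 190 °C) should deliver the allyl group by aromatic Claisen rearrangement to the only free ortho position, giving 2-allyl-4-[3-(tert-butyldimethylsilyloxy)propyl]-6-methoxyphenol F3, which is benzylated (BnBr, K2CO3) to benzyl ether F4. Lemieux–Johnson cleavage (cat. OsO4, NaIO4, 2,6-lutidine, dioxane–water) should give arylacetaldehyde F5, and Pinnick oxidation (NaClO2, NaH2PO4, 2-methyl-2-butene) arylacetic acid F6. Acylation of 8 as in step 4 would give imide F7, the Evans syn-aldol with 12 as in step 6 the aldol F8, and LiBH4 the diol F9. Hydrogenolysis (H2, Pd/C) would remove both benzyl groups to give bisphenol F10. Dilute HCl in THF–water should then ionise the 4-hydroxybenzylic alcohol to its quinone methide, which the neighbouring phenol captures to the 2,3-trans dihydrobenzofuran while the silyl ether is cleaved, giving 25. C3 comes from the aldol and C2 is set trans to it in the ring closure.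

2. Step 9. The 1,3-related alkoxide may suffer O-to-O silyl migration or react sluggishly with dichloroacetylene because of hindrance, and the ynol ether may be lost by thermal retro-ene or sigmatropic pathways during isolation. The fallback builds the two alkyne carbons one at a time without an alkoxide; it sets out from 17 and comes back at 21. Alcohol 17 would be formylated (acetic formic anhydride, pyridine, 0 °C) to formate F11, and dibromo-olefination of the formyl group (CBr4, PPh3, CH2Cl2) should give 2,2-dibromovinyl ether F12. Treatment with n-BuLi (2.2 equiv, −78 °C) should give lithium alkynyl ether 20 by dehydrobromination and bromine–lithium exchange, and cold protonation gives 21.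

3. Step 2. The oxazoline intermediate may eliminate sulfinate to the 5-furyloxazole instead of ring-opening to the formamide salt, and the furan aldehyde may degrade under the strong base. The fallback homologates at the carboxylic acid level; it sets out from 4 and comes back at 7, bypassing steps 2 and 3. Pinnick oxidation of 4 (NaClO2, NaH2PO4, 2-methyl-2-butene, t-BuOH–water) would give 4-[3-(tert-butyldimethylsilyloxy)propyl]furan-2-carboxylic acid F13. Oxalyl chloride with catalytic DMF would give acid chloride F14, and excess diazomethane the diazoketone F15. Wolff rearrangement (cat. PhCO2Ag, Et3N, THF–water) completes the Arndt–Eistert sequence to acid 7.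

**Further compounds**

F1 | step 10 | 3-[4-(allyloxy)-3-methoxyphenyl]propan-1-ol | C=CCOc1ccc(CCCO)cc1OC
F2 | step 10 | {3-[4-(allyloxy)-3-methoxyphenyl]propoxy}(tert-butyl)dimethylsilane | C=CCOc1ccc(CCCO[Si](C)(C)C(C)(C)C)cc1OC
F3 | step 10 | 2-allyl-4-[3-(tert-butyldimethylsilyloxy)propyl]-6-methoxyphenol | C=CCc1cc(CCCO[Si](C)(C)C(C)(C)C)cc(OC)c1O
F4 | step 10 | {3-[3-allyl-4-(benzyloxy)-5-methoxyphenyl]propoxy}(tert-butyl)dimethylsilane | C=CCc1cc(CCCO[Si](C)(C)C(C)(C)C)cc(OC)c1OCc1ccccc1
F5 | step 10 | 2-{2-(benzyloxy)-5-[3-(tert-butyldimethylsilyloxy)propyl]-3-methoxyphenyl}acetaldehyde | O=CCc1cc(CCCO[Si](C)(C)C(C)(C)C)cc(OC)c1OCc1ccccc1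
F6 | step 10 | 2-{2-(benzyloxy)-5-[3-(tert-butyldimethylsilyloxy)propyl]-3-methoxyphenyl}acetic acid | OC(=O)Cc1cc(CCCO[Si](C)(C)C(C)(C)C)cc(OC)c1OCc1ccccc1
F7 | step 10 | (S)-4-benzyl-3-(2-{2-(benzyloxy)-5-[3-(tert-butyldimethylsilyloxy)propyl]-3-methoxyphenyl}acetyl)oxazolidin-2-one | O=C1OC[C@H](Cc2ccccc2)N1C(=O)Cc1cc(CCCO[Si](C)(C)C(C)(C)C)cc(OC)c1OCc1ccccc1
F8 | step 10 | (S)-4-benzyl-3-[(2S,3S)-3-(4-benzyloxy-3,5-dimethoxyphenyl)-2-{2-(benzyloxy)-5-[3-(tert-butyldimethylsilyloxy)propyl]-3-methoxyphenyl}-3-hydroxypropanoyl]oxazolidin-2-one | O=C1OC[C@H](Cc2ccccc2)N1C(=O)[C@@H](c1cc(CCCO[Si](C)(C)C(C)(C)C)cc(OC)c1OCc1ccccc1)[C@H](O)c1cc(OC)c(OCc2ccccc2)c(OC)c1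
F9 | step 10 | (1S,2R)-1-(4-benzyloxy-3,5-dimethoxyphenyl)-2-{2-(benzyloxy)-5-[3-(tert-butyldimethylsilyloxy)propyl]-3-methoxyphenyl}propane-1,3-diol | OC[C@@H](c1cc(CCCO[Si](C)(C)C(C)(C)C)cc(OC)c1OCc1ccccc1)[C@H](O)c1cc(OC)c(OCc2ccccc2)c(OC)c1
F10 | step 10 | (1S,2R)-2-{5-[3-(tert-butyldimethylsilyloxy)propyl]-2-hydroxy-3-methoxyphenyl}-1-(4-hydroxy-3,5-dimethoxyphenyl)propane-1,3-diol | OC[C@@H](c1cc(CCCO[Si](C)(C)C(C)(C)C)cc(OC)c1O)[C@H](O)c1cc(OC)c(O)c(OC)c1
F11 | step 9 | (1S,2R)-1-(4-benzyloxy-3,5-dimethoxyphenyl)-2-{4-[3-(tert-butyldimethylsilyloxy)propyl]furan-2-yl}-3-(triisopropylsilyloxy)propyl formate | CC(C)[Si](C(C)C)(C(C)C)OC[C@@H](c1cc(CCCO[Si](C)(C)C(C)(C)C)co1)[C@H](OC=O)c1cc(OC)c(OCc2ccccc2)c(OC)c1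
F12 | step 9 | (1S,2R)-1-(4-benzyloxy-3,5-dimethoxyphenyl)-2-{4-[3-(tert-butyldimethylsilyloxy)propyl]furan-2-yl}-3-(triisopropylsilyloxy)propyl 2,2-dibromovinyl ether | CC(C)[Si](C(C)C)(C(C)C)OC[C@@H](c1cc(CCCO[Si](C)(C)C(C)(C)C)co1)[C@H](OC=C(Br)Br)c1cc(OC)c(OCc2ccccc2)c(OC)c1
F13 | step 2 | 4-[3-(tert-butyldimethylsilyloxy)propyl]furan-2-carboxylic acid | OC(=O)c1cc(CCCO[Si](C)(C)C(C)(C)C)co1
F14 | step 2 | 4-[3-(tert-butyldimethylsilyloxy)propyl]furan-2-carbonyl chloride | ClC(=O)c1cc(CCCO[Si](C)(C)C(C)(C)C)co1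
F15 | step 2 | 2-diazo-1-{4-[3-(tert-butyldimethylsilyloxy)propyl]furan-2-yl}ethan-1-one | [N-]=[N+]=CC(=O)c1cc(CCCO[Si](C)(C)C(C)(C)C)co1
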